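**Plan**

- Retrosynthesis: the C2–C3 bond of ring C is cut first (carbenoid C–H insertion). This opens the flavanone to an aryl diazomethyl ketone bearing a 3,4-dimethoxybenzyl ether. Next the N2 unit at C3 (diazo transfer), the O1–C2 bond (ether synthesis) and the C4–C4a bond (acylation) are cut.
- Enabling feature: C2 is bonded to both O1 and C1' of the electron-rich ring B. In the open form it is therefore an ArO–CH2–Ar methylene with hydridic C–H bonds, and the chain C3–C4–C4a–C8a–O1–C2 places it six atoms from a carbene at C3.
- Forward order: rings A and B are bought. Ring A is acetylated and its C8a oxygen freed, ring B is attached through O1–C2, the acetyl CH3 becomes the diazo carbon C3, and ring C closes last.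
- Stereochemistry: C2 is the only stereocentre and is created in the ring closure. A chiral dirhodium carboxylate selects the pro-S benzylic hydrogen and inserts with retention. No acid or base follows, so the centre cannot be lost by opening to the chalcone.

Key step: step 5

Assumption: one enantiomer of Rh2(PTTL)4 is taken to select the pro-S hydrogen; which one is not assigned in advance, and either can be made from the corresponding tert-leucine.

**Step 1**
Reactants: 1 1,2,3,5-tetramethoxybenzene
Product: 3 1-(2-hydroxy-3,4,6-trimethoxyphenyl)ethan-1-one, via tetramethoxyacetophenone 2 (not isolated)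
Conditions: AcCl, AlCl3 (2.5 equiv), Et2O, 0 °C → rt; cold dilute HCl
Reagents that add atoms: acetyl chloride, CC(=O)Cl
Why: Friedel–Crafts acylation strikes one of the two equivalent free positions of 1, and in the resulting 2 the AlCl3 chelated to the carbonyl oxygen cleaves the C2 methoxy group, which is ortho to the ketone and pushed out of the ring plane by its two neighbours, faster than the less crowded C6 methoxy group, a long-established way to this phenol.

**Step 2**
Reactants: 3 1-(2-hydroxy-3,4,6-trimethoxyphenyl)ethan-1-one; 4 3,4-dimethoxybenzyl chloride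
Product: 5 1-[2-(3,4-dimethoxybenzyloxy)-3,4,6-trimethoxyphenyl]ethan-1-one
Conditions: K2CO3, KI (cat.), DMF, 60 °C
Reagents that add atoms: none
Why: Williamson ether synthesis, in which the phenoxide of 3 displaces halide from the reactive primary benzylic chloride 4 under iodide catalysis, while carbonate is too weak a base to start enolate chemistry at the methyl ketone.

**Step 3**
Reactants: 5 1-[2-(3,4-dimethoxybenzyloxy)-3,4,6-trimethoxyphenyl]ethan-1-one
Product: 7 4,4,4-trifluoro-1-[2-(3,4-dimethoxybenzyloxy)-3,4,6-trimethoxyphenyl]butane-1,3-dione, via lithium enolate 6 (not isolated)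
Conditions: LiN(SiMe3)2, THF, −78 °C; CF3CO2CH2CF3, −78 °C; cold dilute HCl; used crude
Reagents that add atoms: 2,2,2-trifluoroethyl trifluoroacetate, FC(F)(F)COC(=O)C(F)(F)F
Why: Crossed Claisen condensation, in which deprotonation at the only enolisable position gives the unhindered CH2 enolate 6, which is C-acylated at once by the very electrophilic trifluoroacetate and so activates C3 for diazo transfer.

**Step 4**
Reactants: 7 4,4,4-trifluoro-1-[2-(3,4-dimethoxybenzyloxy)-3,4,6-trimethoxyphenyl]butane-1,3-dione
Product: 8 2-diazo-1-[2-(3,4-dimethoxybenzyloxy)-3,4,6-trimethoxyphenyl]ethan-1-one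
Conditions: MsN3, Et3N, H2O (1 equiv), MeCN, rt; 10% NaOH wash; chromatography on Et3N-washed SiO2
Reagents that add atoms: methanesulfonyl azide, CS(=O)(=O)N=[N+]=[N-]
Why: Regitz diazo transfer in its detrifluoroacetylative variant, in which the diketone enolate attacks the terminal azide nitrogen and the adduct fragments by passing the more electrophilic trifluoroacetyl group to the sulfonamide nitrogen, leaving the terminal diazoketone.

**Step 5**
Reactants: 8 2-diazo-1-[2-(3,4-dimethoxybenzyloxy)-3,4,6-trimethoxyphenyl]ethan-1-one
Product: 9 (2S)-2-(3,4-dimethoxyphenyl)-5,7,8-trimethoxychroman-4-one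
Conditions: Rh2(PTTL)4, that is dirhodium tetrakis[N-phthaloyl-tert-leucinate] (1 mol %, of the handedness that delivers 9), 4 Å MS, CH2Cl2, 0 °C, slow addition of 8; recrystallisation from EtOAc–hexane
Reagents that add atoms: none
Why: Rh2(PTTL)4 is attacked by the diazo carbon of 8, N2 leaves, and the electrophilic rhodium-bound carbene at C3 takes a benzylic C–H bond of the OCH2Ar group in one concerted but asynchronous, hydride-transfer-like event that forms C2–C3 and C3–H and frees the catalyst. The closest known reaction type is the enantioselective intramolecular C–H insertion of ortho-alkoxyaryl diazoketones to 2-substituted chroman-4-ones under chiral dirhodium carboxylates, and insertion into ArO–CH2–Ar groups with phthaloyl amino acid catalysts is equally familiar from 2-aryldihydrobenzofuran synthesis. Ring C closes by 1,6-insertion through a six-membered transition state made of C3, C4, C4a, C8a, O1 and C2, a 1,5-insertion being impossible because the fifth atom is O1. C2 is controlled by the catalyst alone: the four N-phthaloyl-tert-leucinate ligands of the chosen enantiomer wall in the carbene so that only the pro-S hydrogen can be presented with ring B pointing out of the pocket, and insertion with retention then gives 2S. The step needs insertion to beat attack of O1 on the carbene (five-membered oxonium ylide, then 1,2-shift of the benzyl group) and needs the OCH2Ar group to react in place of the C5 methoxy group, whose C–H bonds are also 1,6 to the carbene. The substrate provides for both, since O1 is a weakly basic aryl ether oxygen crowded by the acyl group and the C8 methoxy group and its rhodium-bound ylide can revert, while the positive charge building at C2 is shared by O1 and the 3,4-dimethoxyphenyl ring, which makes this secondary C–H bond far more reactive than a primary OCH3 bond; rhodium carboxylates, unlike copper catalysts, also lean towards insertion.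

**Compound list**

1 | 1,2,3,5-tetramethoxybenzene | COc1cc(OC)c(OC)c(OC)c1 | starting material
2 | 1-(2,3,4,6-tetramethoxyphenyl)ethan-1-one | CC(=O)c1c(OC)cc(OC)c(OC)c1OC | intermediate
3 | 1-(2-hydroxy-3,4,6-trimethoxyphenyl)ethan-1-one | CC(=O)c1c(OC)cc(OC)c(OC)c1O | intermediate
4 | 3,4-dimethoxybenzyl chloride | COc1ccc(CCl)cc1OC | starting material
5 | 1-[2-(3,4-dimethoxybenzyloxy)-3,4,6-trimethoxyphenyl]ethan-1-one | CC(=O)c1c(OC)cc(OC)c(OC)c1OCc1ccc(OC)c(OC)c1 | intermediate
6 | lithium enolate of 5 (lithium 1-[2-(3,4-dimethoxybenzyloxy)-3,4,6-trimethoxyphenyl]ethen-1-olate) | [Li+].[O-]C(=C)c1c(OC)cc(OC)c(OC)c1OCc1ccc(OC)c(OC)c1 | intermediate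
7 | 4,4,4-trifluoro-1-[2-(3,4-dimethoxybenzyloxy)-3,4,6-trimethoxyphenyl]butane-1,3-dione | O=C(CC(=O)C(F)(F)F)c1c(OC)cc(OC)c(OC)c1OCc1ccc(OC)c(OC)c1 | intermediate
8 | 2-diazo-1-[2-(3,4-dimethoxybenzyloxy)-3,4,6-trimethoxyphenyl]ethan-1-one | COc1ccc(COc2c(C(=O)C=[N+]=[N-])c(OC)cc(OC)c2OC)cc1OC | intermediate
9 | (2S)-2-(3,4-dimethoxyphenyl)-5,7,8-trimethoxychroman-4-one | COc1ccc([C@@H]2CC(=O)c3c(OC)cc(OC)c(OC)c3O2)cc1OC | target

**Step count**

Total step count: 5. Longest linear sequence: 5 (1 → 3 → 5 → 7 → 8 → 9).

**Steps most likely to fail**

Step 5.
- What may go wrong: the carbenoid may be diverted by oxonium ylide formation at O1 and migration of the benzyl group. Hydride transfer may become stepwise and blur the stereochemical outcome. An acceptor-only carbene may also discriminate poorly between the two enantiotopic hydrogens.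
- Fallback: it sets out from 3 and comes back at 9, and it forms C2–C1' instead of C2–C3.
- Heating 3 with N,N-dimethylformamide dimethyl acetal should give the enaminone (E)-3-(dimethylamino)-1-(2-hydroxy-3,4,6-trimethoxyphenyl)prop-2-en-1-one F1.
- Brief treatment of this with HCl in CH2Cl2 closes it to 5,7,8-trimethoxy-4H-chromen-4-one F2.
- Known asymmetric conjugate addition of commercial 3,4-dimethoxyphenylboronic acid to the chromone then delivers 9. The conditions are Pd(OCOCF3)2, the t-BuPyOx antipode that leads to the 2S series, NH4PF6, H2O, ClCH2CH2Cl, 60 °C.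

Step 4.
- What may go wrong: diazo transfer to the crowded, largely enolised or hydrated diketone may be slow. Nitrogen may also be lost during isolation through acid-triggered participation of an ortho ether oxygen.
- Fallback: it sets out from 5 and comes back at 8, avoids sulfonyl azides, and stays basic to the end.
- Enolate 6 is silylated (LiN(SiMe3)2, Me3SiCl, THF, −78 °C) to {1-[2-(3,4-dimethoxybenzyloxy)-3,4,6-trimethoxyphenyl]ethenyloxy}trimethylsilane F3.
- NBS in THF at −78 °C brominates the enol ether faster than the arenes and gives 2-bromo-1-[2-(3,4-dimethoxybenzyloxy)-3,4,6-trimethoxyphenyl]ethan-1-one F4.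
- N,N'-ditosylhydrazine with DBU in THF at 0 °C alkylates at nitrogen and eliminates two sulfinate units to give 8.

Step 1.
- What may go wrong: discrimination between the two methoxy groups ortho to the ketone may be poor, or ether cleavage may run on past the monophenol stage.
- Fallback: it sets out from 1 and comes back at 3, and replaces selective cleavage by selective alkylation.
- 1 is acetylated to 2 as before, and 2 is heated with excess AlCl3 in MeCN until both ortho methoxy groups are gone. Any mixture of phenols is thereby funnelled into 1-(2,6-dihydroxy-3,4-dimethoxyphenyl)ethan-1-one F5.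
- One equivalent of MeI with K2CO3 in acetone should then methylate the C6 hydroxyl, which has only H5 beside it. The crowded C2 hydroxyl stays locked in its hydrogen bond to the carbonyl, which gives 3.

**Further compounds**
F1 | step 5 | (E)-3-(dimethylamino)-1-(2-hydroxy-3,4,6-trimethoxyphenyl)prop-2-en-1-one | CN(C)/C=C/C(=O)c1c(OC)cc(OC)c(OC)c1O
F2 | step 5 | 5,7,8-trimethoxy-4H-chromen-4-one | COc1cc(OC)c2c(=O)ccoc2c1OC
F3 | step 4 | {1-[2-(3,4-dimethoxybenzyloxy)-3,4,6-trimethoxyphenyl]ethenyloxy}trimethylsilane | C=C(O[Si](C)(C)C)c1c(OC)cc(OC)c(OC)c1OCc1ccc(OC)c(OC)c1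
F4 | step 4 | 2-bromo-1-[2-(3,4-dimethoxybenzyloxy)-3,4,6-trimethoxyphenyl]ethan-1-one | O=C(CBr)c1c(OC)cc(OC)c(OC)c1OCc1ccc(OC)c(OC)c1
F5 | step 1 | 1-(2,6-dihydroxy-3,4-dimethoxyphenyl)ethan-1-one | CC(=O)c1c(O)cc(OC)c(OC)c1O
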